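**Strategy.** Ring B (C4a–C5–C6–C7–C8–C8a, isochromene numbering) is cut across C4a–C8a and C6–C7. Its C6(O)–C7(OH)(CH3)–C8(=O) array is an acyloin pattern, and C8a is the α-carbon of the C8 ketone. One amine/carbene relay operation therefore joins the acyclic 1,2-diketone 3 (C7, C8, C8a, C1) with enynal 7 (C6, C5, C4a and the C4–C3–propenyl chain): a Michael addition forges C4a–C8a, and an intramolecular cross-benzoin forges C6–C7 and sets C7. C6 reduction, esterification, selenoxide desaturation to the C4a=C8a enynone and a fluoride-triggered 6-endo oxa-Michael closure of pyran ring A finish the target.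

Key step: step 5

Remark (assumption): atoms carry the isochromene numbering of the target (C1, O2, C3, C4, C4a, C5–C8, C8a; ring A = pyran, ring B = carbocycle); 1, 4, 5 and 11 are taken as commercial, 4 and 5 as pure E isomers; the two organocatalyst antipodes in step 5 are chosen as the matched pair that delivers (7S).

**Step 1**
Reactants: 1 pent-3-yn-1-ol
Product: 2 tert-butyl(dimethyl)(pent-3-yn-1-yloxy)silane
Conditions: TBSCl, imidazole, CH2Cl2, 0 °C to rt
Reagents that add atoms: tert-butyl(chloro)dimethylsilane, CC(C)(C)[Si](C)(C)Cl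
Why: Silyl ether formation masks the future C1 hydroxyl, so that the alkyne can be oxidised and the diketone cannot close to a hemiketal.

**Step 2**
Reactants: 2 tert-butyl(dimethyl)(pent-3-yn-1-yloxy)silane
Product: 3 5-{[tert-butyl(dimethyl)silyl]oxy}pentane-2,3-dione
Conditions: RuCl3·xH2O (2 mol %), NaIO4, NaHCO3, MgSO4, EtOAc/MeCN/H2O, 0 °C
Reagents that add atoms: sodium periodate, [Na+].[O-]I(=O)(=O)=O
Why: Catalytic RuO4 oxidation of an internal alkyne to the 1,2-diketone should install C7=O and C8=O, the buffered, short reaction sparing the primary silyl ether.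

**Step 3**
Reactants: 4 (2E)-pent-2-en-4-yn-1-ol; 5 (1E)-1-bromoprop-1-ene
Product: 6 (2E,6E)-octa-2,6-dien-4-yn-1-ol
Conditions: Pd(PPh3)2Cl2 (2 mol %), CuI (4 mol %), Et3N, THF, rt
Reagents that add atoms: none
Why: Sonogashira coupling of the terminal alkyne with the vinyl bromide proceeds with retention of both alkene geometries and assembles C3–C4 and the propenyl group.

**Step 4**
Reactants: 6 (2E,6E)-octa-2,6-dien-4-yn-1-ol
Product: 7 (2E,6E)-octa-2,6-dien-4-ynal
Conditions: MnO2, CH2Cl2, rt
Reagents that add atoms: none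
Why: Allylic oxidation with MnO2 should give the enynal (C6 aldehyde, C5=C4a acceptor) without touching the enyne; it is used directly.

**Step 5**
Reactants: 3 5-{[tert-butyl(dimethyl)silyl]oxy}pentane-2,3-dione; 7 (2E,6E)-octa-2,6-dien-4-ynal
Product: 9 (2S,4R,5R)-4-({[tert-butyl(dimethyl)silyl]oxy}methyl)-2-hydroxy-2-methyl-5-[(3E)-pent-3-en-1-yn-1-yl]cyclohexane-1,3-dione, via Michael aldehyde 8 (not isolated)
Conditions: diphenylprolinol trimethylsilyl ether (20 mol %), aminoindanol-derived N-pentafluorophenyl triazolium tetrafluoroborate (10 mol %), NaOAc (10 mol %), CHCl3, rt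
Reagents that add atoms: none
Why: Proposed new method: the secondary amine converts 7 into an iminium ion, to which the more substituted (C8a) enol of diketone 3 adds at C4a (first bond); the liberated aldehyde 8 is captured by the triazolylidene carbene as an acyl anion equivalent that attacks the C7 carbonyl (second bond) before the carbene is released. The closest known reaction type is the relay amine/carbene Michael–cross-benzoin cascade of enals with 1,3-dicarbonyl donors, which gives five-membered acyloins; here the 1,2-diketone places the acceptor carbonyl one atom further away. Ring B closes by 6-exo-trig attack of the acyl anion equivalent on the acetyl carbonyl. C4a is set by the amine, whose diarylmethyl group shields one face of the iminium ion, C7 by the chiral triazolium within the matched pair, and C8a equilibrates to the trans arrangement; C4a and C8a are erased later. The step needs donor regioselectivity (the C8a enol is the more substituted, conjugated one), 1,4- over 1,6-addition (iminium β-carbon), C7 over C8 as acceptor (C8 is more hindered and can sit as the enol towards C8a) and carbene capture of 8 faster than enamine aldolisation, which the fast intramolecular benzoin step should secure.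

**Step 6**
Reactants: 9 (2S,4R,5R)-4-({[tert-butyl(dimethyl)silyl]oxy}methyl)-2-hydroxy-2-methyl-5-[(3E)-pent-3-en-1-yn-1-yl]cyclohexane-1,3-dione
Product: 10 (2S,3S,5R,6R)-6-({[tert-butyl(dimethyl)silyl]oxy}methyl)-2,3-dihydroxy-2-methyl-5-[(3E)-pent-3-en-1-yn-1-yl]cyclohexan-1-one
Conditions: NaBH4 (0.4 equiv), MeOH/CH2Cl2, −78 °C
Reagents that add atoms: none
Why: Hydride reduction should select the less hindered C6 ketone (C8 is flanked by the branched C8a) and enter axially, anti to the axial C7–O bond of the chair that keeps the C7 methyl, C8a and C4a substituents equatorial, giving the equatorial (6S) alcohol cis to the C7 hydroxyl.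

**Step 7**
Reactants: 11 2,4-dihydroxy-6-methylbenzaldehyde
Product: 12 2-hydroxy-6-methyl-4-{[tri(propan-2-yl)silyl]oxy}benzaldehyde
Conditions: TIPSCl, imidazole, CH2Cl2, 0 °C
Reagents that add atoms: chlorotri(propan-2-yl)silane, CC(C)[Si](Cl)(C(C)C)C(C)C
Why: Silylation should take the free para hydroxyl selectively, the ortho hydroxyl being tied up in a hydrogen bond to the aldehyde.

**Step 8**
Reactants: 12 2-hydroxy-6-methyl-4-{[tri(propan-2-yl)silyl]oxy}benzaldehyde
Product: 13 2-methoxy-6-methyl-4-{[tri(propan-2-yl)silyl]oxy}benzaldehyde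
Conditions: MeI, K2CO3, acetone, 40 °C
Reagents that add atoms: iodomethane, CI
Why: Williamson O-methylation of the remaining phenol; the bulky aryl silyl ether should survive carbonate in dry acetone.

**Step 9**
Reactants: 13 2-methoxy-6-methyl-4-{[tri(propan-2-yl)silyl]oxy}benzaldehyde
Product: 14 2-methoxy-6-methyl-4-{[tri(propan-2-yl)silyl]oxy}benzoic acid
Conditions: NaClO2, NaH2PO4, 2-methylbut-2-ene, t-BuOH/H2O, rt
Reagents that add atoms: sodium chlorite, [Na+].[O-]Cl=O
Why: Pinnick oxidation converts the hindered, electron-rich aldehyde into the acid, the alkene scavenger removing hypochlorous acid before it can chlorinate the arene.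

**Step 10**
Reactants: 10 (2S,3S,5R,6R)-6-({[tert-butyl(dimethyl)silyl]oxy}methyl)-2,3-dihydroxy-2-methyl-5-[(3E)-pent-3-en-1-yn-1-yl]cyclohexan-1-one; 14 2-methoxy-6-methyl-4-{[tri(propan-2-yl)silyl]oxy}benzoic acid
Product: 16 (1S,2S,4R,5R)-4-({[tert-butyl(dimethyl)silyl]oxy}methyl)-2-hydroxy-2-methyl-3-oxo-5-[(3E)-pent-3-en-1-yn-1-yl]cyclohexyl 2-methoxy-6-methyl-4-{[tri(propan-2-yl)silyl]oxy}benzoate, via aroyl chloride 15 (not isolated)
Conditions: 14, 1-chloro-N,N,2-trimethylprop-1-en-1-amine, CH2Cl2, 0 °C to rt; then 10, Et3N, DMAP, CH2Cl2, rt to 40 °C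
Reagents that add atoms: none
Why: Neutral acid chloride formation followed by DMAP-catalysed acylation should esterify only the equatorial secondary C6 hydroxyl, the tertiary C7 hydroxyl being too hindered, with retention at C6.

**Step 11**
Reactants: 16 (1S,2S,4R,5R)-4-({[tert-butyl(dimethyl)silyl]oxy}methyl)-2-hydroxy-2-methyl-3-oxo-5-[(3E)-pent-3-en-1-yn-1-yl]cyclohexyl 2-methoxy-6-methyl-4-{[tri(propan-2-yl)silyl]oxy}benzoate
Product: 19 (1S,6S)-4-({[tert-butyl(dimethyl)silyl]oxy}methyl)-6-methyl-5-oxo-3-[(3E)-pent-3-en-1-yn-1-yl]-6-[(trimethylsilyl)oxy]cyclohex-3-en-1-yl 2-methoxy-6-methyl-4-{[tri(propan-2-yl)silyl]oxy}benzoate, via bis-silyl enol ether 17 (not isolated), via C8a selenide 18 (not isolated)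
Conditions: TMSOTf, Et3N, CH2Cl2, −78 to 0 °C; PhSeCl, −78 °C; then H2O2 (30 % aq.), pyridine, 0 °C to rt
Reagents that add atoms: trimethylsilyl trifluoromethanesulfonate, C[Si](C)(C)OS(=O)(=O)C(F)(F)F
Why: α-Selenenylation/selenoxide elimination: the C8 ketone can enolise only towards C8a, the enol silane should be selenenylated at −78 °C faster than the enyne and from the face opposite the axial C7 oxygen (PhSe cis to H-4a), and the selenoxide should eliminate syn towards H-4a and not towards the oxygen-bearing C1, installing C4a=C8a.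

**Step 12**
Reactants: 19 (1S,6S)-4-({[tert-butyl(dimethyl)silyl]oxy}methyl)-6-methyl-5-oxo-3-[(3E)-pent-3-en-1-yn-1-yl]-6-[(trimethylsilyl)oxy]cyclohex-3-en-1-yl 2-methoxy-6-methyl-4-{[tri(propan-2-yl)silyl]oxy}benzoate
Product: 21 comazaphilone G, via desilylated enynone 20 (not isolated)
Conditions: TBAF, AcOH, THF, 0 °C to rt; then AgOTf (5 mol %), rt
Reagents that add atoms: none
Why: Buffered fluoride cleaves the three silyl ethers, and the freed C1 hydroxyl should add to C3, the δ-carbon of the C8=O/C8a=C4a/C4≡C3 enynone, in a silver-assisted 6-endo-dig oxa-Michael cycloisomerisation that closes pyran ring A (the 5-exo mode would be anti-Michael); the acetic acid buffer guards the C6 ester against vinylogous elimination and no stereocenter is touched.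

**Compound list**

1 | pent-3-yn-1-ol | CC#CCCO | starting material
2 | tert-butyl(dimethyl)(pent-3-yn-1-yloxy)silane | CC#CCCO[Si](C)(C)C(C)(C)C | intermediate
3 | 5-{[tert-butyl(dimethyl)silyl]oxy}pentane-2,3-dione | CC(=O)C(=O)CCO[Si](C)(C)C(C)(C)C | intermediate
4 | (2E)-pent-2-en-4-yn-1-ol | OC/C=C/C#C | starting material
5 | (1E)-1-bromoprop-1-ene | C/C=C/Br | starting material
6 | (2E,6E)-octa-2,6-dien-4-yn-1-ol | OC/C=C/C#C/C=C/C | intermediate
7 | (2E,6E)-octa-2,6-dien-4-ynal | O=C/C=C/C#C/C=C/C | intermediate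
8 | (3R,4R)-4-({[tert-butyl(dimethyl)silyl]oxy}methyl)-5,6-dioxo-3-[(3E)-pent-3-en-1-yn-1-yl]heptanal | O=CC[C@@H](C#C/C=C/C)[C@H](CO[Si](C)(C)C(C)(C)C)C(=O)C(C)=O | intermediate
9 | (2S,4R,5R)-4-({[tert-butyl(dimethyl)silyl]oxy}methyl)-2-hydroxy-2-methyl-5-[(3E)-pent-3-en-1-yn-1-yl]cyclohexane-1,3-dione | O=C1[C@@](C)(O)C(=O)C[C@@H](C#C/C=C/C)[C@@H]1CO[Si](C)(C)C(C)(C)C | intermediate
10 | (2S,3S,5R,6R)-6-({[tert-butyl(dimethyl)silyl]oxy}methyl)-2,3-dihydroxy-2-methyl-5-[(3E)-pent-3-en-1-yn-1-yl]cyclohexan-1-one | O=C1[C@@](C)(O)[C@@H](O)C[C@@H](C#C/C=C/C)[C@@H]1CO[Si](C)(C)C(C)(C)C | intermediate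
11 | 2,4-dihydroxy-6-methylbenzaldehyde | Cc1cc(O)cc(O)c1C=O | starting material
12 | 2-hydroxy-6-methyl-4-{[tri(propan-2-yl)silyl]oxy}benzaldehyde | Cc1cc(O[Si](C(C)C)(C(C)C)C(C)C)cc(O)c1C=O | intermediate
13 | 2-methoxy-6-methyl-4-{[tri(propan-2-yl)silyl]oxy}benzaldehyde | COc1cc(O[Si](C(C)C)(C(C)C)C(C)C)cc(C)c1C=O | intermediate
14 | 2-methoxy-6-methyl-4-{[tri(propan-2-yl)silyl]oxy}benzoic acid | COc1cc(O[Si](C(C)C)(C(C)C)C(C)C)cc(C)c1C(=O)O | intermediate
15 | 2-methoxy-6-methyl-4-{[tri(propan-2-yl)silyl]oxy}benzoyl chloride | COc1cc(O[Si](C(C)C)(C(C)C)C(C)C)cc(C)c1C(=O)Cl | intermediate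
16 | (1S,2S,4R,5R)-4-({[tert-butyl(dimethyl)silyl]oxy}methyl)-2-hydroxy-2-methyl-3-oxo-5-[(3E)-pent-3-en-1-yn-1-yl]cyclohexyl 2-methoxy-6-methyl-4-{[tri(propan-2-yl)silyl]oxy}benzoate | O=C1[C@@](C)(O)[C@@H](OC(=O)c2c(C)cc(O[Si](C(C)C)(C(C)C)C(C)C)cc2OC)C[C@@H](C#C/C=C/C)[C@@H]1CO[Si](C)(C)C(C)(C)C | intermediate
17 | bis(trimethylsilyl) derivative of 16: trimethylsilyl enol ether of the C8 ketone (C8=C8a) and trimethylsilyl ether of the C7 hydroxyl; C4a, C6 and C7 configured as in 16 | C1(O[Si](C)(C)C)[C@@](C)(O[Si](C)(C)C)[C@@H](OC(=O)c2c(C)cc(O[Si](C(C)C)(C(C)C)C(C)C)cc2OC)C[C@@H](C#C/C=C/C)C=1CO[Si](C)(C)C(C)(C)C | intermediate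
18 | C8a phenylselenide of the C7 trimethylsilyl ether of 16 (PhSe cis to H-4a; C4a, C6 and C7 as in 16) | O=C1[C@@](C)(O[Si](C)(C)C)[C@@H](OC(=O)c2c(C)cc(O[Si](C(C)C)(C(C)C)C(C)C)cc2OC)C[C@@H](C#C/C=C/C)[C@@]1([Se]c3ccccc3)CO[Si](C)(C)C(C)(C)C | intermediate
19 | (1S,6S)-4-({[tert-butyl(dimethyl)silyl]oxy}methyl)-6-methyl-5-oxo-3-[(3E)-pent-3-en-1-yn-1-yl]-6-[(trimethylsilyl)oxy]cyclohex-3-en-1-yl 2-methoxy-6-methyl-4-{[tri(propan-2-yl)silyl]oxy}benzoate | C/C=C/C#CC1=C(CO[Si](C)(C)C(C)(C)C)C(=O)[C@@](C)(O[Si](C)(C)C)[C@@H](OC(=O)c2c(C)cc(O[Si](C(C)C)(C(C)C)C(C)C)cc2OC)C1 | intermediate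
20 | (1S,6S)-6-hydroxy-4-(hydroxymethyl)-6-methyl-5-oxo-3-[(3E)-pent-3-en-1-yn-1-yl]cyclohex-3-en-1-yl 4-hydroxy-2-methoxy-6-methylbenzoate | C/C=C/C#CC1=C(CO)C(=O)[C@@](C)(O)[C@@H](OC(=O)c2c(C)cc(O)cc2OC)C1 | intermediate
21 | comazaphilone G, (6S,7S)-7-hydroxy-7-methyl-8-oxo-3-[(1E)-prop-1-en-1-yl]-5,6,7,8-tetrahydro-1H-isochromen-6-yl 4-hydroxy-2-methoxy-6-methylbenzoate | C/C=C/C1=CC2=C(CO1)C(=O)[C@@](C)(O)[C@@H](OC(=O)c1c(C)cc(O)cc1OC)C2 | target

**Totals.** Total step count: 12. Longest linear sequence: 7 steps (1, 2, 5, 6, 10, 11, 12).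

**Steps most likely to fail**

Step 5 (bears the label). What may go wrong:
- enamine aldolisation of the Michael aldehyde onto the diketone instead of carbene capture;
- carbene addition to the enal before the Michael step (homoenolate pathways with the diketone);
- benzoin closure onto C8 (five-membered ring);
- Michael addition through the methyl-side enol, or β-elimination of the silyloxy group from the donor.

Fallback with known chemistry, setting out from 3 and 7 and coming back at 9: 3 would be converted with TMSCl/Et3N into its trimethylsilyl enol ether (3Z)-5-{[tert-butyl(dimethyl)silyl]oxy}-3-[(trimethylsilyl)oxy]pent-3-en-2-one F1, which would be added to 7 in a Mukaiyama–Michael reaction under imidazolidinone iminium catalysis. Aldehyde 8 would be isolated after desilylative work-up and closed in a separate intramolecular crossed aldehyde–ketone benzoin reaction (chiral triazolium salt, Et3N) to 9.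

Step 6. What may go wrong: competing reduction of the C8 ketone, or hydride delivery from the face that gives the trans diol (for example through chelation or intramolecular delivery from the C7 oxygen). Fallback, setting out from 9 and coming back at 10: biocatalytic reduction with a ketoreductase (NADP+ cofactor, propan-2-ol as hydride source, phosphate buffer/DMSO), the enzyme being selected from a panel for the C6 ketone and the (6S) alcohol; no new compound is made.

Step 11. What may go wrong: selenenylation of the enyne instead of the enol silane, attack of selenium on the face that places it anti to H-4a so that syn-elimination stalls, or elimination towards C1. Fallback, setting out from 16 and coming back at 20: direct dehydrogenation with 2-iodoxybenzoic acid and 4-methoxypyridine N-oxide in DMSO to the free-hydroxy enynone (1S,6S)-4-({[tert-butyl(dimethyl)silyl]oxy}methyl)-6-hydroxy-6-methyl-5-oxo-3-[(3E)-pent-3-en-1-yn-1-yl]cyclohex-3-en-1-yl 2-methoxy-6-methyl-4-{[tri(propan-2-yl)silyl]oxy}benzoate F2, which would be taken into the fluoride conditions of step 12 and rejoin the route at 20.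

**Further compounds**

F1 | step 5 | (3Z)-5-{[tert-butyl(dimethyl)silyl]oxy}-3-[(trimethylsilyl)oxy]pent-3-en-2-one | CC(=O)/C(O[Si](C)(C)C)=C/CO[Si](C)(C)C(C)(C)C
F0 | step 6 | none | none
F2 | step 11 | (1S,6S)-4-({[tert-butyl(dimethyl)silyl]oxy}methyl)-6-hydroxy-6-methyl-5-oxo-3-[(3E)-pent-3-en-1-yn-1-yl]cyclohex-3-en-1-yl 2-methoxy-6-methyl-4-{[tri(propan-2-yl)silyl]oxy}benzoate | C/C=C/C#CC1=C(CO[Si](C)(C)C(C)(C)C)C(=O)[C@@](C)(O)[C@@H](OC(=O)c2c(C)cc(O[Si](C(C)C)(C(C)C)C(C)C)cc2OC)C1
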